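## Analysis of the target

Numbering used throughout: ring A is C1–C2–C3–C4–C5; the cyclobutane is C1–C5–C6–C10; ring B is C6–C7–C8–C9–C10; the butenolide is C6–O6–C12(=O)–C11=C7; C13 sits on C11, C14 on C10, C15 on C4.

The target 35 is a 5-4-5 carbotricycle with a butenolide fused across C6–C7. It carries acetates on O2 and O13, an (E)-2-methylbut-2-enoate (tiglate) on O8 and a free tertiary hydroxyl on C4. There are seven stereocentres (C1, C2, C4, C5, C6, C8, C10). Rings A and B lie on the same face of the cyclobutane (cis-syn-cis), so H1, H5, C14 and O6 share the other face. In ring A, O2 and O4 are cis to each other and to H1/H5, and C15 points into the fold between the rings. O8 lies on the outer face of ring B, cis to C14 and O6. C6 and C10 are adjacent, fully substituted carbons of the four-membered ring. The sensitive groups are an allylic acetate on an electron-poor alkene, a tiglate that does not survive hydrogenation or bromine, a tertiary alcohol, and a strained ring whose C6 hydroxy/C7 ketone stage can undergo an acyloin shift with ring enlargement. The difficulties are the cyclobutane with two contiguous quaternary carbons, the syn ring fusion, and four oxygens that must end up differently acylated. The strategy rests on the fact that C1 is bonded to C2, C5 and C10. Taking C5 out of the four-membered ring leaves a C1–C6–C10 cyclopropane spiro-linked to ring A at C1. A carbene at C5 puts C5 back into the C1–C6 bond and gives a C1=C5 cyclobutene, whose ring-fusion configuration is then set by hydrogenation.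

## Retrosynthetic reasoning

**Esters and C13.** Target 35 comes from diol 34 by acetylating the primary O13 and the secondary O2 together; the tertiary O4 stays free. Diol 34 comes from silyl ether 33. The C11–C13 bond of 33 is cut back to bromo butenolide 32, so the forward step is an sp2–sp3 coupling with a hydroxymethyl tin reagent. This cut is preferred to oxidising a C13 methyl, because an allylic oxidation would have to choose between C13 and the activated C8–H. The tiglate of 32 is put on diol 31 after the bromination that gives 30, since bromine would attack the tiglate alkene.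

**Butenolide.** Bromide 30 comes from butenolide 28, and 28 is cut at C7=C11 and O6–C12 to α-ketol 26 plus a two-carbon ylide reagent. Forward, the tertiary hydroxyl is acylated and the ring closes by Wittig olefination at C7. The ketol is exposed only at this point, by hydrogenolysis of benzyl ether 25, to limit the chance of an acyloin shift.

**O8.** Ketone 25 comes from enol silane 23 and that from ketone 22. C8 is the only enolisable position, and the oxidant should enter from the outer face of ring B because the inner face is covered by ring A and C15.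

**Ring fusion.** Ketone 22 comes from alcohol 21, and 21 from cyclobutene 20 by adding H2 across C1=C5. Both hydroxyls of 20 (on C4 and C7) lie on the face of O6 and C14, so a hydroxyl-directed catalyst should deliver H1 and H5 there and fold ring A toward ring B. A benzyl ether must survive this step, so a homogeneous iridium catalyst is used and debenzylation is a separate, later step. Diol 20 comes from the fully protected cyclobutene 19.

**Key disconnection.** In 19 the C5–C6 bond is cut and C1–C6 is re-formed. This leads to N-tosylhydrazone 16 of spiro ketone 14, through hydrazone 15. Forward, a carbene at C5 must shift C6 from C1 to C5. No stereocentre is made, and the configuration at C1 of 14 is irrelevant.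

**Cyclopropane.** Spiro ketone 14 is cut at C1–C6 and C1–C10 into diazo ketone 13 and enol ether 5. Two changes are made against the most direct version of this union:

- C7 carries a silyloxy stereocentre, not a ketal. A ketal would leave the two faces of the enol ether enantiotopic, so the sense of C6/C10 relative to ring A would depend on remote induction. With the C7 stereocentre the carbenoid adds anti to O7, and ring B alone fixes C6/C10. An allylic ketal oxygen could also trap the carbenoid as an ylide.
- The carbenoid of 13 has a hydrogen on C2 next to a silyloxy group. A 1,2-shift of this hydrogen is the main threat to the step and is met by a bulky dirhodium carboxylate at low temperature.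

**Ring A.** Diazo ketone 13 comes from ketone 11 by diazo transfer at C1. Ketone 11 comes via 10 from diol 9, epoxy alcohol 8 and allylic alcohol 7. Alcohol 7 comes from enone 6 by addition of a methyl nucleophile anti to the silyloxy group, which sets C4. The epoxide/hydride sequence moves the oxygen onto C5.

**Ring B.** Enol ether 5 comes from alcohol 4, from enone 3, from dione 1 and bromide 2. The only stereocentre (C7) is set by catalytic asymmetric reduction.

## Alternatives that were turned down

**Alternative 1:** The C7–C8 bond of ring B is cut one acylation before 35. Forward, CrCl2 with catalytic NiCl2 would insert into the C7 enol triflate of the spiro butenolide aldehyde A1, and the C7 nucleophile would add to the C8 aldehyde to give the 8-hydroxy tetracycle A2.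
- For it: the chromium chemistry tolerates esters, the lactone and the tertiary alcohol, and only the tigloylation would remain. On endgame economy it is stronger than the chosen route, which needs thirteen steps after its key step.
- Against it: A1 already contains the cyclobutane with both quaternary carbons and the correct relation to ring A, so the hardest part of the structure is only moved into the preparation of A1. C8 is formed in the ring closure with no clear control of its hydroxyl toward the outer face. The allylic C13 acetate sits next to the metallated carbon and can be ionised by zerovalent nickel.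
- Comparison: the chosen strategy gives an answer for the four-membered ring itself and sets C8 on a rigid tricycle.

**Alternative 2:** The C6–C10 bond is cut. Forward, near-UV irradiation of the ring A-fused 2-benzyloxy-5-methyltropone A3 would close the 4π system in a disrotatory sense to the bicyclo[3.2.0]heptadienone A4.
- For it: one photochemical step makes the cyclobutene, ring B and both quaternary carbons from a flat precursor, and A4 carries a C7 ketone and a C8=C9 alkene for later oxygenation. In step count to the tricyclic core it is stronger than the chosen route, and it reaches the same type of C1=C5 cyclobutene as 19.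
- Against it: A3 is planar, so the sense of C6/C10 relative to C2/C4 would depend only on remote ring A substituents. Photoproducts of 2-alkoxytropones are themselves photolabile and a second closure mode competes. A3, a bicyclic tropolone ether with two stereocentres, is a demanding target.
- Comparison: the chosen strategy fixes C6/C10 through the C7 stereocentre of 5 and uses only ground-state chemistry after a convergent union of two simple rings.

**Alternative 3:** C6–C7 and C11–C12 are cut, and C6–C10 is traced back to a ring contraction. Forward, photolysis of the diazo ketone A5 would shift C10 from C12 to C6 (Wolff contraction to the cyclobutane), and the C6=C12=O unit so formed would add to the C7≡C11 triple bond to give the cyclobutenone A6.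
- For it: the cascade forms the cyclobutane, ring B and the C7=C11 alkene with C13 and O8 already in place. On the endgame, and on C13 in particular, it is stronger than the chosen route.
- Against it: A6 has C12 bonded to C6, so an oxygen must still be inserted between C6 and C12 on a spiro-linked pair of four-membered rings. A5 needs C1, C5 and C10 set on a bicyclo[3.3.0]octane plus an acyclic C8 stereocentre, so the syn relation of the rings must be built before the key step. The cascade has to run through a very strained, fully substituted ketene.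
- Comparison: the chosen strategy postpones the ring fusion to a directed hydrogenation and forms the lactone oxygen bond directly, without a later insertion.

Key step: step 13

## Assumptions (one line each)

- Compound 6 is taken as a catalogue chemical; the same enantiomer is reached in three steps (O-silylation, acetate methanolysis, allylic oxidation) from (1S,4R)-cis-4-acetoxy-2-cyclopenten-1-ol.
- Step 10 is expected to give both C1 epimers of 14; compounds 14–18 are drawn as one of them, and both converge on 19 because C1 becomes trigonal.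
- Compound 1 is drawn as the dione and reacts through its enol.

## Route

Step 1
Reactants: 1 3-methylcyclopentane-1,2-dione (cyclotene); 2 benzyl bromide
Product: 3 2-(benzyloxy)-3-methylcyclopent-2-en-1-one
Conditions: K2CO3, DMF, rt
Reagents that add atoms: none
Why: Williamson O-alkylation of the enol (diosphenol) form of 1 under mild base; the enol oxygen is the usual site of alkylation for this cyclic 1,2-dione.

Step 2
Reactants: 3 2-(benzyloxy)-3-methylcyclopent-2-en-1-one
Product: 4 (S)-2-(benzyloxy)-3-methylcyclopent-2-en-1-ol
Conditions: (R)-2-methyl-CBS-oxazaborolidine (10 mol %), BH3·SMe2, THF, −20 °C; MeOH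
Reagents that add atoms: none
Why: Corey–Bakshi–Shibata reduction; the alkoxy-substituted alkenyl arm acts as the large group against the ring CH2, so the (R)-catalyst should give the (S)-carbinol, which becomes C7.

Step 3
Reactants: 4 (S)-2-(benzyloxy)-3-methylcyclopent-2-en-1-ol
Product: 5 ring B enol ether (S)-{[2-(benzyloxy)-3-methylcyclopent-2-en-1-yl]oxy}triethylsilane
Conditions: Et3SiCl, imidazole, DMF, 0 °C
Reagents that add atoms: chlorotriethylsilane, CC[Si](Cl)(CC)CC
Why: Standard silylation of a secondary allylic alcohol under basic conditions that spare the enol ether; the triethylsilyl group is chosen so that it later leaves together with the C4 silyl ether while the C2 tert-butyldimethylsilyl ether stays.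

Step 4
Reactants: 6 (S)-4-[(tert-butyldimethylsilyl)oxy]cyclopent-2-en-1-one
Product: 7 (1R,4S)-4-[(tert-butyldimethylsilyl)oxy]-1-methylcyclopent-2-en-1-ol
Conditions: MeLi, THF, −78 °C; aq NH4Cl
Reagents that add atoms: methyllithium, [Li]C
Why: 1,2-Addition of an organolithium to the enone; the nucleophile enters anti to the silyloxy group, which sets C4 with its hydroxyl cis to O2.

Step 5
Reactants: 7 (1R,4S)-4-[(tert-butyldimethylsilyl)oxy]-1-methylcyclopent-2-en-1-ol
Product: 8 all-cis epoxy alcohol 4-[(tert-butyldimethylsilyl)oxy]-2-methyl-6-oxabicyclo[3.1.0]hexan-2-ol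
Conditions: VO(acac)2 (cat.), t-BuOOH, CH2Cl2, 0 °C
Reagents that add atoms: tert-butyl hydroperoxide, CC(C)(C)OO
Why: Hydroxyl-directed vanadium-catalysed epoxidation of a cyclic allylic alcohol delivers oxygen to the face of the C4 hydroxyl; the C5 centre made here is oxidised away in step 7, so only the position of the oxygen matters.

Step 6
Reactants: 8 all-cis epoxy alcohol
Product: 9 4-[(tert-butyldimethylsilyl)oxy]-1-methylcyclopentane-1,2-diol (three oxygens cis)
Conditions: LiEt3BH (3 equiv), THF, 0 °C to rt; H2O
Reagents that add atoms: none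
Why: SN2 opening of the epoxide by hydride from the face opposite the epoxide oxygen; attack at C1, whose neighbour C2 shows only hydrogen on that face, is preferred over attack at the neopentyl C5 next to the C4 methyl, so the oxygen stays on C5.

Step 7
Reactants: 9 4-[(tert-butyldimethylsilyl)oxy]-1-methylcyclopentane-1,2-diol
Product: 10 4-[(tert-butyldimethylsilyl)oxy]-2-hydroxy-2-methylcyclopentan-1-one (hydroxyl cis to silyloxy)
Conditions: Dess–Martin periodinane, NaHCO3, CH2Cl2, 0 °C
Reagents that add atoms: none
Why: Dess–Martin oxidation of the secondary alcohol of a secondary/tertiary 1,2-diol to the α-hydroxy ketone; the buffered, non-basic medium avoids β-elimination of the C2 silyloxy group.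

Step 8
Reactants: 10 4-[(tert-butyldimethylsilyl)oxy]-2-hydroxy-2-methylcyclopentan-1-one
Product: 11 4-[(tert-butyldimethylsilyl)oxy]-2-methyl-2-[(triethylsilyl)oxy]cyclopentan-1-one
Conditions: Et3SiOTf, 2,6-lutidine, CH2Cl2, −78 to 0 °C
Reagents that add atoms: triethylsilyl trifluoromethanesulfonate, CC[Si](CC)(CC)OS(=O)(=O)C(F)(F)F
Why: A silyl triflate with a hindered pyridine base silylates tertiary alcohols; the base is too weak to enolise the ketone toward C1.

Step 9
Reactants: 11 4-[(tert-butyldimethylsilyl)oxy]-2-methyl-2-[(triethylsilyl)oxy]cyclopentan-1-one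
Product: 13 ring A diazo ketone 2-diazo-3-[(tert-butyldimethylsilyl)oxy]-5-methyl-5-[(triethylsilyl)oxy]cyclopentan-1-one, via trifluoroacetyl ketone 12 (not isolated)
Conditions: LiN(SiMe3)2, THF, −78 °C; CF3CO2CH2CF3; aq HCl work-up; then MeSO2N3, Et3N, H2O, MeCN, rt
Reagents that add atoms: methanesulfonyl azide, CS(=O)(=O)N=[N+]=[N-]; 2,2,2-trifluoroethyl trifluoroacetate, FC(F)(F)C(=O)OCC(F)(F)F (trifluoroacetyl group of 12 only)
Why: Regitz-type detrifluoroacetylative diazo transfer: the enolate can form only toward C1 (C4 has no hydrogen), is acylated at −78 °C before the β-silyloxy group can be lost, and the 1,3-dicarbonyl 12 takes up the diazo group with loss of the activating acyl group.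

Step 10
Reactants: 13 ring A diazo ketone; 5 ring B enol ether
Product: 14 spiro cyclopropyl ketone (precursor of the key step)
Conditions: Rh2(esp)2 (1 mol %), 5 (3 equiv), CH2Cl2, −78 to −30 °C, slow addition of 13
Reagents that add atoms: none
Why: Dirhodium-carboxylate-catalysed cyclopropanation of an electron-rich enol ether by an α-diazo ketone; a bulky bridging carboxylate at low temperature is the setting in which cyclic α-diazo carbonyl compounds add to alkenes faster than the β-hydrogen shifts. The carbenoid adds to the face of 5 anti to the C7 silyloxy group, which sets C6 and C10; C1 forms as epimers that both serve.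

Step 11
Reactants: 14 spiro cyclopropyl ketone
Product: 15 hydrazone of 14
Conditions: N2H4·H2O (10 equiv), EtOH, 80 °C
Reagents that add atoms: hydrazine, NN
Why: Hydrazone formation with the smallest and most nucleophilic condensation partner, suited to a ketone flanked by two fully substituted carbons; the basic medium does not ionise the alkoxy-substituted cyclopropane and an azine cannot form for steric reasons.

Step 12
Reactants: 15 hydrazone of 14
Product: 16 N-tosylhydrazone of 14
Conditions: TsCl, pyridine, CH2Cl2, 0 °C
Reagents that add atoms: p-toluenesulfonyl chloride, Cc1ccc(cc1)S(Cl)(=O)=O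
Why: N-Sulfonylation of the terminal NH2 of a hydrazone gives the N-tosylhydrazone without acid or heat.

Step 13
Reactants: 16 N-tosylhydrazone of 14
Product: 19 C1=C5 cyclobutene tricycle, via sodium salt 17 (not isolated), via diazoalkane 18 (not isolated)
Conditions: NaH (1.1 equiv), THF, 0 °C to rt; solvent exchange to diglyme, 140 °C
Reagents that add atoms: sodium hydride, [Na+].[H-] (sodium of 17)
Why: NaH removes the sulfonamide proton to give salt 17, which on heating expels p-toluenesulfinate to form diazoalkane 18 and, after loss of N2, a singlet carbene at C5 (aprotic Bamford–Stevens conditions). The empty p orbital at C5 is aligned with the C1–C6 and C1–C10 bonds of the adjacent cyclopropane; C6 shifts from C1 to C5 with its bonding pair and with retention, while the carbene lone pair becomes the C1=C5 π bond. The closest known reaction type is the ring enlargement of cyclopropylcarbenes made from tosylhydrazone salts, including the parent spiro[2.4]heptan-4-ylidene to bicyclo[3.2.0]hept-1(5)-ene case. The four-membered ring C1–C5–C6–C10 is closed by a 1,2-alkyl shift that enlarges the three-membered ring, not by cyclisation of a chain, so no ring-size rule applies. No stereocentre is formed: C1 becomes trigonal, so both C1 epimers of 16 converge, and C2, C4, C6, C7 and C10 are carried through unchanged. The step needs migration of C1–C6 rather than C1–C10; both carbons are fully substituted, so the choice is electronic, and the oxygen lone pair on C6 makes C1–C6 the more electron-rich bond toward the electron-poor carbene centre. Competing carbene paths are limited by the structure: C4 and C1 carry no hydrogen (no 1,2-hydrogen shift), fragmentation to an alkene and an alkyne would need a cyclopentyne, and C–H insertion into the silyl groups is slower than ring enlargement of a cyclopropylcarbene. The product is a bicyclo[3.2.0]hept-1(5)-ene whose cyclobutene cannot open in the allowed conrotatory sense because C6–C10 is held in ring B, so it should survive the temperature of the step.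

Step 14
Reactants: 19 C1=C5 cyclobutene tricycle
Product: 20 cyclobutene 4,7-diol
Conditions: HF·pyridine, pyridine, THF, 0 °C
Reagents that add atoms: none
Why: Buffered HF·pyridine cleaves the two triethylsilyl ethers while the secondary tert-butyldimethylsilyl ether persists; fluoride rather than protic acid spares the allylic tertiary C4–O bond.

Step 15
Reactants: 20 cyclobutene 4,7-diol
Product: 21 saturated cis-syn-cis tricycle 4,7-diol
Conditions: [Ir(cod)(PCy3)(py)]PF6 (10 mol %), H2 (5 bar), CH2Cl2, rt
Reagents that add atoms: none
Why: Hydroxyl-directed hydrogenation with a cationic iridium catalyst, the usual choice for tetrasubstituted alkenes; the allylic C4 hydroxyl and the homoallylic C7 hydroxyl both lie on the face of O6 and C14, so H1 and H5 are delivered there and ring A folds toward ring B. The benzyl ether is not cleaved by this catalyst.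

Step 16
Reactants: 21 saturated cis-syn-cis tricycle 4,7-diol
Product: 22 tricyclic C7 ketone
Conditions: Dess–Martin periodinane, NaHCO3, CH2Cl2, rt
Reagents that add atoms: none
Why: Dess–Martin oxidation of the only secondary alcohol; O6 is still benzylated, so no α-ketol is present at this stage.

Step 17
Reactants: 22 tricyclic C7 ketone
Product: 23 C7 silyl enol ether 4-silyl ether
Conditions: Et3SiOTf (2.5 equiv), Et3N, CH2Cl2, −78 to 0 °C
Reagents that add atoms: triethylsilyl trifluoromethanesulfonate, CC[Si](CC)(CC)OS(=O)(=O)C(F)(F)F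
Why: Silyl triflate and amine convert the ketone into its silyl enol ether (only C8 carries α-hydrogen) and silylate the tertiary C4 hydroxyl in the same operation.

Step 18
Reactants: 23 C7 silyl enol ether 4-silyl ether
Product: 25 8-(triethylsilyloxy) C7 ketone, via silyloxy epoxide 24 (not isolated)
Conditions: dimethyldioxirane, acetone/CH2Cl2, −40 °C; then rt
Reagents that add atoms: dimethyldioxirane, CC1(C)OO1
Why: Rubottom oxidation: the enol ether is epoxidised from the outer face of ring B (the inner face is covered by ring A and C15) and a 1,4-silyl shift on warming gives the α-silyloxy ketone; this sets C8 with O8 cis to O6 and C14.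

Step 19
Reactants: 25 8-(triethylsilyloxy) C7 ketone
Product: 26 α-ketol (6-hydroxy 7-ketone)
Conditions: H2 (1 atm), Pd(OH)2/C, EtOAc, rt
Reagents that add atoms: none
Why: Hydrogenolysis of the benzyl C–O bond under neutral conditions; silyl ethers survive in ethyl acetate and the α-ketol is not exposed to acid or base.

Step 20
Reactants: 26 α-ketol
Product: 28 butenolide (C11–H), via ester ylide 27 (not isolated)
Conditions: Ph3P=C=C=O (1.5 equiv), toluene, 100 °C
Reagents that add atoms: (triphenylphosphoranylidene)ketene, O=C=C=P(c1ccccc1)(c1ccccc1)c1ccccc1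
Why: The tertiary hydroxyl adds to the cumulated ylide to give the acyl phosphorane 27, which closes by intramolecular Wittig olefination at the C7 ketone; this is an established neutral butenolide annulation for hindered tertiary α-ketols.

Step 21
Reactants: 28 butenolide (C11–H)
Product: 30 11-bromo butenolide, via dibromide 29 (not isolated)
Conditions: Br2, CH2Cl2, 0 °C; then Et3N
Reagents that add atoms: bromine, BrBr
Why: Addition of bromine to the butenolide alkene, then E1cB loss of HBr (acidic H11, bromide from C7), is the usual entry to α-bromo butenolides; it is done here because 28 contains no other alkene.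

Step 22
Reactants: 30 11-bromo butenolide
Product: 31 bromo butenolide 4,8-diol
Conditions: HF·pyridine, pyridine, THF, 0 °C
Reagents that add atoms: none
Why: As in step 14, triethylsilyl ethers are cleaved selectively and the C2 tert-butyldimethylsilyl ether stays.

Step 23
Reactants: 31 bromo butenolide 4,8-diol
Product: 32 8-tiglate
Conditions: tiglic acid, 2,4,6-trichlorobenzoyl chloride, Et3N, toluene; then 31, DMAP, rt
Reagents that add atoms: tiglic acid, C/C=C(\C)C(O)=O
Why: Yamaguchi esterification through the mixed anhydride acylates the secondary C8 hydroxyl and leaves the tertiary C4 hydroxyl alone; the (E)-alkene of the tiglate is the stable isomer and is kept.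

Step 24
Reactants: 32 8-tiglate
Product: 33 13-hydroxy compound
Conditions: Bu3SnCH2OH (1.5 equiv), Pd(PPh3)4 (10 mol %), dioxane, 90 °C
Reagents that add atoms: (tributylstannyl)methanol, OC[Sn](CCCC)(CCCC)CCCC
Why: Stille coupling of an alkenyl bromide with a hydroxymethyl stannane; zerovalent palladium inserts into the C11–Br bond activated by the lactone carbonyl, and esters and the free tertiary alcohol are tolerated.

Step 25
Reactants: 33 13-hydroxy compound
Product: 34 2,13-diol
Conditions: HF·pyridine, THF, rt
Reagents that add atoms: none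
Why: Fluoride cleavage of the remaining silyl ether under mildly acidic conditions that leave the tiglate, the lactone and the allylic alcohol intact.

Step 26
Reactants: 34 2,13-diol
Product: 35 target CNP0210373.1
Conditions: Ac2O, pyridine, DMAP (cat.), CH2Cl2, 0 °C
Reagents that add atoms: acetic anhydride, CC(=O)OC(C)=O
Why: Acetylation of the primary C13 and secondary C2 hydroxyls; the tertiary C4 hydroxyl does not react at 0 °C.

## Compound list

1 | 3-methylcyclopentane-1,2-dione (cyclotene) | CC1CCC(=O)C1=O | starting material
2 | benzyl bromide | BrCc1ccccc1 | starting material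
3 | 2-(benzyloxy)-3-methylcyclopent-2-en-1-one | CC1=C(OCc2ccccc2)C(=O)CC1 | intermediate
4 | (S)-2-(benzyloxy)-3-methylcyclopent-2-en-1-ol | CC1=C(OCc2ccccc2)[C@@H](O)CC1 | intermediate
5 | (S)-{[2-(benzyloxy)-3-methylcyclopent-2-en-1-yl]oxy}triethylsilane (ring B: C6 OBn, C10 Me, C7 OSiEt3) | CC1=C(OCc2ccccc2)[C@@H](O[Si](CC)(CC)CC)CC1 | intermediate
6 | (S)-4-[(tert-butyldimethylsilyl)oxy]cyclopent-2-en-1-one | O=C1C[C@H](O[Si](C)(C)C(C)(C)C)C=C1 | starting material
7 | (1R,4S)-4-[(tert-butyldimethylsilyl)oxy]-1-methylcyclopent-2-en-1-ol (hydroxyl cis to silyloxy; C4 carbinol, C5=C1 alkene, C2 silyloxy) | O[C@]1(C)C[C@H](O[Si](C)(C)C(C)(C)C)C=C1 | intermediate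
8 | 4-[(tert-butyldimethylsilyl)oxy]-2-methyl-6-oxabicyclo[3.1.0]hexan-2-ol (epoxide oxygen, hydroxyl and silyloxy all cis) | O[C@]1(C)C[C@H](O[Si](C)(C)C(C)(C)C)[C@@H]2O[C@H]12 | intermediate
9 | 4-[(tert-butyldimethylsilyl)oxy]-1-methylcyclopentane-1,2-diol (three oxygens cis) | O[C@@H]1[C@](C)(O)C[C@H](O[Si](C)(C)C(C)(C)C)C1 | intermediate
10 | 4-[(tert-butyldimethylsilyl)oxy]-2-hydroxy-2-methylcyclopentan-1-one (hydroxyl cis to silyloxy; C5 ketone) | O=C1[C@](C)(O)C[C@H](O[Si](C)(C)C(C)(C)C)C1 | intermediate
11 | 4-[(tert-butyldimethylsilyl)oxy]-2-methyl-2-[(triethylsilyl)oxy]cyclopentan-1-one (same configuration) | O=C1[C@](C)(O[Si](CC)(CC)CC)C[C@H](O[Si](C)(C)C(C)(C)C)C1 | intermediate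
12 | 5-(trifluoroacetyl) derivative of 11 (acyl group on C1) | O=C1[C@](C)(O[Si](CC)(CC)CC)C[C@H](O[Si](C)(C)C(C)(C)C)C1C(=O)C(F)(F)F | intermediate (not isolated)
13 | 2-diazo-3-[(tert-butyldimethylsilyl)oxy]-5-methyl-5-[(triethylsilyl)oxy]cyclopentan-1-one (O2 and O4 cis) | O=C1[C@](C)(O[Si](CC)(CC)CC)C[C@H](O[Si](C)(C)C(C)(C)C)C1=[N+]=[N-] | intermediate
14 | 1-(benzyloxy)-5'-[(tert-butyldimethylsilyl)oxy]-3',5-dimethyl-2,3'-bis[(triethylsilyl)oxy]spiro[bicyclo[3.1.0]hexane-6,1'-cyclopentan]-2'-one (C6/C10 cis, both trans to O7; drawn C1 epimer has the C5 carbonyl on the side of OBn and C14) | O=C1[C@](C)(O[Si](CC)(CC)CC)C[C@H](O[Si](C)(C)C(C)(C)C)[C@]12[C@@]3(C)CC[C@H](O[Si](CC)(CC)CC)[C@@]23OCc2ccccc2 | intermediate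
15 | hydrazone of 14 at C5 | NN=C1[C@](C)(O[Si](CC)(CC)CC)C[C@H](O[Si](C)(C)C(C)(C)C)[C@]12[C@@]3(C)CC[C@H](O[Si](CC)(CC)CC)[C@@]23OCc2ccccc2 | intermediate
16 | N-tosylhydrazone of 14 at C5 | Cc1ccc(cc1)S(=O)(=O)NN=C1[C@](C)(O[Si](CC)(CC)CC)C[C@H](O[Si](C)(C)C(C)(C)C)[C@]12[C@@]3(C)CC[C@H](O[Si](CC)(CC)CC)[C@@]23OCc2ccccc2 | intermediate
17 | sodium salt of 16 | [Na+].Cc1ccc(cc1)S(=O)(=O)[N-]N=C1[C@](C)(O[Si](CC)(CC)CC)C[C@H](O[Si](C)(C)C(C)(C)C)[C@]12[C@@]3(C)CC[C@H](O[Si](CC)(CC)CC)[C@@]23OCc2ccccc2 | intermediate (not isolated)
18 | C5 diazoalkane of the spiro system | [N-]=[N+]=C1[C@](C)(O[Si](CC)(CC)CC)C[C@H](O[Si](C)(C)C(C)(C)C)[C@]12[C@@]3(C)CC[C@H](O[Si](CC)(CC)CC)[C@@]23OCc2ccccc2 | intermediate (not isolated)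
19 | C1=C5 cyclobutene tricycle: 2-OTBS, 4-Me, 4-OSiEt3, 6-OBn, 7-OSiEt3, 10-Me (O2, O4, OBn, C14 and O7 on one face, ring B carbons on the other) | C1C[C@]2(C)C=3[C@@H](O[Si](C)(C)C(C)(C)C)C[C@@](C)(O[Si](CC)(CC)CC)C3[C@]2(OCc2ccccc2)[C@H]1O[Si](CC)(CC)CC | intermediate
20 | cyclobutene 4,7-diol (2-OTBS, 6-OBn) | C1C[C@]2(C)C=3[C@@H](O[Si](C)(C)C(C)(C)C)C[C@@](C)(O)C3[C@]2(OCc2ccccc2)[C@H]1O | intermediate
21 | saturated cis-syn-cis tricycle 4,7-diol (H1 and H5 cis to O4, O6 and C14) | C1C[C@]2(C)[C@@H]3[C@@H](O[Si](C)(C)C(C)(C)C)C[C@@](C)(O)[C@@H]3[C@]2(OCc2ccccc2)[C@H]1O | intermediate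
22 | tricyclic C7 ketone (4-OH, 2-OTBS, 6-OBn) | C1C[C@]2(C)[C@@H]3[C@@H](O[Si](C)(C)C(C)(C)C)C[C@@](C)(O)[C@@H]3[C@]2(OCc2ccccc2)C1=O | intermediate
23 | C7=C8 triethylsilyl enol ether, 4-OSiEt3 | C1C[C@]2(C)[C@@H]3[C@@H](O[Si](C)(C)C(C)(C)C)C[C@@](C)(O[Si](CC)(CC)CC)[C@@H]3[C@]2(OCc2ccccc2)C=1O[Si](CC)(CC)CC | intermediate
24 | 7,8-epoxide of 23 (oxygen on the outer face of ring B) | [C@H]12C[C@]3(C)[C@@H]4[C@@H](O[Si](C)(C)C(C)(C)C)C[C@@](C)(O[Si](CC)(CC)CC)[C@@H]4[C@]3(OCc3ccccc3)[C@@]1(O[Si](CC)(CC)CC)O2 | intermediate (not isolated)
25 | 8-(triethylsilyloxy) C7 ketone (O8 cis to O6 and C14) | CC[Si](CC)(CC)O[C@H]1C[C@]2(C)[C@@H]3[C@@H](O[Si](C)(C)C(C)(C)C)C[C@@](C)(O[Si](CC)(CC)CC)[C@@H]3[C@]2(OCc2ccccc2)C1=O | intermediate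
26 | α-ketol: 6-hydroxy 7-ketone | CC[Si](CC)(CC)O[C@H]1C[C@]2(C)[C@@H]3[C@@H](O[Si](C)(C)C(C)(C)C)C[C@@](C)(O[Si](CC)(CC)CC)[C@@H]3[C@]2(O)C1=O | intermediate
27 | 6-O-[(triphenylphosphoranylidene)acetyl] ester of 26 | CC[Si](CC)(CC)O[C@H]1C[C@]2(C)[C@@H]3[C@@H](O[Si](C)(C)C(C)(C)C)C[C@@](C)(O[Si](CC)(CC)CC)[C@@H]3[C@]2(OC(=O)C=P(c2ccccc2)(c2ccccc2)c2ccccc2)C1=O | intermediate (not isolated)
28 | tetracyclic butenolide with C11–H (2-OTBS, 4-OSiEt3, 8-OSiEt3) | CC[Si](CC)(CC)O[C@H]1C[C@]2(C)[C@@H]3[C@@H](O[Si](C)(C)C(C)(C)C)C[C@@](C)(O[Si](CC)(CC)CC)[C@@H]3[C@@]23OC(=O)C=C13 | intermediate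
29 | 7,11-dibromide of 28 (trans addition, C7/C11 configuration not defined) | CC[Si](CC)(CC)O[C@H]1C[C@]2(C)[C@@H]3[C@@H](O[Si](C)(C)C(C)(C)C)C[C@@](C)(O[Si](CC)(CC)CC)[C@@H]3[C@@]23OC(=O)C(Br)C13Br | intermediate (not isolated)
30 | 11-bromo butenolide | CC[Si](CC)(CC)O[C@H]1C[C@]2(C)[C@@H]3[C@@H](O[Si](C)(C)C(C)(C)C)C[C@@](C)(O[Si](CC)(CC)CC)[C@@H]3[C@@]23OC(=O)C(Br)=C13 | intermediate
31 | 11-bromo butenolide 4,8-diol (2-OTBS) | O[C@H]1C[C@]2(C)[C@@H]3[C@@H](O[Si](C)(C)C(C)(C)C)C[C@@](C)(O)[C@@H]3[C@@]23OC(=O)C(Br)=C13 | intermediate
32 | 8-tiglate of 31 | C/C=C(\C)C(=O)O[C@H]1C[C@]2(C)[C@@H]3[C@@H](O[Si](C)(C)C(C)(C)C)C[C@@](C)(O)[C@@H]3[C@@]23OC(=O)C(Br)=C13 | intermediate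
33 | 13-hydroxy 8-tiglate (2-OTBS) | C/C=C(\C)C(=O)O[C@H]1C[C@]2(C)[C@@H]3[C@@H](O[Si](C)(C)C(C)(C)C)C[C@@](C)(O)[C@@H]3[C@@]23OC(=O)C(CO)=C13 | intermediate
34 | 2,13-diol 8-tiglate | C/C=C(\C)C(=O)O[C@H]1C[C@]2(C)[C@@H]3[C@@H](O)C[C@@](C)(O)[C@@H]3[C@@]23OC(=O)C(CO)=C13 | intermediate
35 | CNP0210373.1: 2,13-di-O-acetyl 8-O-tigloyl tetracyclic lactone | C/C=C(\C)C(=O)O[C@H]1C[C@]2(C)[C@@H]3[C@@H](OC(C)=O)C[C@@](C)(O)[C@@H]3[C@@]23OC(=O)C(COC(C)=O)=C13 | target

## Step count and least certain steps

Total step count: 26. Longest linear sequence: 23 steps (from 6 through steps 4–26); the ring B branch (steps 1–3) joins at step 10.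

**Step 13 (key step).** The most likely failure is a shift of the C1–C10 bond in place of C1–C6, giving the transposed cyclobutene, or insertion of the carbene into a C–H bond of the neighbouring silyl ether. Both are favoured by the high temperature needed to break down 17. The fallback replaces the thermal free carbene by a rhodium carbenoid made below 0 °C. It sets out from hydrazone 15, which is dehydrogenated with activated dimethyl sulfoxide ((COCl)2, DMSO, Et3N, THF, −78 °C) to the diazoalkane 18 of the compound list. Rh2(OAc)4 (1 mol %) at −78 to −20 °C then gives a metal-bound carbenoid in which the 1,2-shift has more cationic character, so the oxygen-substituted C6 should be chosen more strongly. The route is rejoined at 19. This fallback makes no compound outside the list (F0).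

**Step 10.** The most likely failure is that the 1,2-shift of the C2 hydrogen within the rhodium carbenoid, helped by the geminal silyloxy group, outpaces capture by the hindered tetrasubstituted alkene. The fallback builds the four-membered ring by enone–alkene [2+2] photocycloaddition and enters the route after the key step. It sets out from 7 and 5:
- Fluoride (Bu4NF, THF) gives cis-1-methylcyclopent-4-ene-1,3-diol F1.
- MnO2 oxidises only the secondary allylic alcohol, to (R)-4-hydroxy-4-methylcyclopent-2-en-1-one F2.
- Et3SiOTf/2,6-lutidine gives the silyl ether F3, in which C2 is the carbonyl and C1=C5 the alkene.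
- Irradiation (350 nm, CH2Cl2, −40 °C) of F3 with excess 5 should give the head-to-tail photoadduct F4. The alkoxy carbon C6 bonds to the enone β-carbon C5 and C10 bonds to C1; ring B is again attacked anti to O7; a mixture of cis-fused isomers at C1/C5 is expected.
- Dehydrogenation of the ketone (2-iodoxybenzoic acid, DMSO, 70 °C) can only form C1=C5, because C4 has no hydrogen. It removes the C1/C5 mixture and gives the cyclobutene enone F5.
- NaBH4/CeCl3·7H2O reduction, with hydride entering anti to the C4 silyloxy group, gives the allylic alcohol F6.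
- t-BuMe2SiCl/imidazole gives 19, where the route is rejoined.

**Step 11.** The most likely failure is that condensation stalls at a carbonyl flanked by two fully substituted carbons, or that forcing conditions open the alkoxy-substituted cyclopropane. The fallback unmasks the neighbouring oxygen first. From 14, HF·pyridine removes both triethylsilyl groups to give the 4,7-dihydroxy spiro ketone F7. Its α-hydroxy ketone is less shielded and should condense with p-toluenesulfonyl hydrazide (MeOH, 50 °C) to the dihydroxy tosylhydrazone F8. Et3SiOTf/2,6-lutidine restores both silyl ethers and gives 16, where the route is rejoined; steps 11 and 12 are bypassed.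

**Step 20.** The most likely failure is an acyloin shift of the α-ketol 26 at the temperature of the Wittig closure (C5 moves from C6 to C7 and the four-membered ring is enlarged), or failure of the hindered ketone to react. The fallback acylates in the cold and closes with a phosphonate. From 26, bromoacetyl bromide/pyridine at 0 °C gives the 6-O-bromoacetate F9; an acylated ketol cannot undergo the shift. P(OEt)3 at 110 °C (Arbuzov reaction) gives the phosphonoacetate F10. LiCl/DBU in MeCN closes the ring by intramolecular Horner–Wadsworth–Emmons reaction to 28, where the route is rejoined.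

## Further compounds

F0 | step 13 | none | none
F1 | step 10 | cis-1-methylcyclopent-4-ene-1,3-diol | O[C@]1(C)C[C@H](O)C=C1
F2 | step 10 | (R)-4-hydroxy-4-methylcyclopent-2-en-1-one | O[C@]1(C)CC(=O)C=C1
F3 | step 10 | (R)-4-methyl-4-[(triethylsilyl)oxy]cyclopent-2-en-1-one | CC[Si](CC)(CC)O[C@]1(C)CC(=O)C=C1
F4 | step 10 | head-to-tail photoadduct: cyclobutane tricycle with C2 ketone, 4-OSiEt3, 6-OBn, 7-OSiEt3, 10-Me (cis-fused, mixture at C1/C5) | C1C[C@]2(C)C3C(=O)C[C@@](C)(O[Si](CC)(CC)CC)C3[C@]2(OCc2ccccc2)[C@H]1O[Si](CC)(CC)CC
F5 | step 10 | C1=C5 cyclobutene enone (C2 ketone) | C1C[C@]2(C)C=3C(=O)C[C@@](C)(O[Si](CC)(CC)CC)C3[C@]2(OCc2ccccc2)[C@H]1O[Si](CC)(CC)CC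
F6 | step 10 | C1=C5 cyclobutene 2-ol (hydroxyl cis to O4) | C1C[C@]2(C)C=3[C@@H](O)C[C@@](C)(O[Si](CC)(CC)CC)C3[C@]2(OCc2ccccc2)[C@H]1O[Si](CC)(CC)CC
F7 | step 11 | 4,7-dihydroxy spiro ketone (2-OTBS, 6-OBn) | O=C1[C@](C)(O)C[C@H](O[Si](C)(C)C(C)(C)C)[C@]12[C@@]3(C)CC[C@H](O)[C@@]23OCc2ccccc2
F8 | step 11 | N-tosylhydrazone of F7 | Cc1ccc(cc1)S(=O)(=O)NN=C1[C@](C)(O)C[C@H](O[Si](C)(C)C(C)(C)C)[C@]12[C@@]3(C)CC[C@H](O)[C@@]23OCc2ccccc2
F9 | step 20 | 6-O-bromoacetate of 26 | CC[Si](CC)(CC)O[C@H]1C[C@]2(C)[C@@H]3[C@@H](O[Si](C)(C)C(C)(C)C)C[C@@](C)(O[Si](CC)(CC)CC)[C@@H]3[C@]2(OC(=O)CBr)C1=O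
F10 | step 20 | 6-O-(diethoxyphosphoryl)acetate of 26 | CC[Si](CC)(CC)O[C@H]1C[C@]2(C)[C@@H]3[C@@H](O[Si](C)(C)C(C)(C)C)C[C@@](C)(O[Si](CC)(CC)CC)[C@@H]3[C@]2(OC(=O)CP(=O)(OCC)OCC)C1=O
A1 | alternative 1 | spiro butenolide with C7 enol triflate and C8 aldehyde | O=CC[C@]1(C)[C@@H]2[C@@H](OC(C)=O)C[C@@](C)(O)[C@@H]2[C@@]13OC(=O)C(COC(C)=O)=C3OS(=O)(=O)C(F)(F)F
A2 | alternative 1 | 8-hydroxy tetracycle (35 without the tiglate) | O[C@H]1C[C@]2(C)[C@@H]3[C@@H](OC(C)=O)C[C@@](C)(O)[C@@H]3[C@@]23OC(=O)C(COC(C)=O)=C13
A3 | alternative 2 | ring A-fused 2-benzyloxy-5-methyltropone | O=C1C=CC(C)=C2[C@@H](OC(C)=O)C[C@@](C)(O)C2=C1OCc1ccccc1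
A4 | alternative 2 | ring A-fused 1-benzyloxy-5-methylbicyclo[3.2.0]hepta-3,6-dien-2-one | O=C1C=C[C@]2(C)C=3[C@@H](OC(C)=O)C[C@@](C)(O)C3[C@@]21OCc1ccccc1
A5 | alternative 3 | C6 diazo ketone of the bicyclo[3.3.0]octanone with the C7≡C11 alkyne side chain | CC(C)(C)[Si](C)(C)O[C@H](C#CCOC(C)=O)C[C@]1(C)[C@@H]2[C@@H](OC(C)=O)C[C@@](C)(O[Si](CC)(CC)CC)[C@@H]2C(=[N+]=[N-])C1=O
A6 | alternative 3 | cyclobutenone tetracycle (C12 bonded to C6) | CC(C)(C)[Si](C)(C)O[C@H]1C[C@]2(C)[C@@H]3[C@@H](OC(C)=O)C[C@@](C)(O[Si](CC)(CC)CC)[C@@H]3[C@@]23C(=O)C(COC(C)=O)=C13
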